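The dimer is cut by retro-Diels–Alder cleavage of C2–C4′ and C14–C15′ (guaiane numbering; primes mark the spiro half). This gives dehydrozaluzanin C and its 1,2-dehydro derivative, so one monomer serves both halves. Everything then rests on the C6–C7 bond of that monomer. The key step exploits the trans-fused α-methylene-γ-butyrolactone O–C6–C7–C11(=C13)–C12 on seven-membered ring B. A ring A aldehyde (C6, silyloxycyclopentene, C5 stereocentre) meets a (Z)-2-(methoxycarbonyl)allylboronate bearing the C8–C10 bromobutenyl chain. One operation forms C6–C7, sets C6 and C7, moves the alkene to C11=C13 and closes the lactone.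

Key step: step 8

Assumption: in the target string, H5 of the unprimed (diene-derived) half lies on the same face as H6, opposite to the arrangement at C5′. C5 is a γ-position of the C1=C2–C3=O enone and is configurationally mobile, so it is addressed in the last step.

Step 1
Reactants: 1 (1S,4R)-4-hydroxycyclopent-2-en-1-yl acetate
Product: 2 (1S,4R)-4-(tert-butyldimethylsilyloxy)cyclopent-2-en-1-yl acetate
Conditions: TBSCl, imidazole, DMF, 0 °C → rt
Reagents that add atoms: tert-butyldimethylsilyl chloride, CC(C)(C)[Si](C)(C)Cl
Why: Imidazole-promoted O-silylation of the free allylic alcohol; no stereocentre is touched.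

Step 2
Reactants: 2 silyloxy acetate; 3 nitromethane
Product: 4 tert-butyl(dimethyl){[(1R,4S)-4-(nitromethyl)cyclopent-2-en-1-yl]oxy}silane (cis)
Conditions: MeNO2 (10 equiv), Cs2CO3, Pd(PPh3)4 (5 mol %), THF, 45 °C
Reagents that add atoms: none
Why: Tsuji–Trost allylic alkylation: zerovalent palladium ionises the acetate with inversion and the soft nitronate attacks anti to the metal at the allyl terminus remote from the silyloxy group, so net retention gives the cis-1,4 product and carries the acetate-bearing centre over into C5.

Step 3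
Reactants: 4 cis nitromethyl silyl ether
Product: 6 (1S,4R)-4-(tert-butyldimethylsilyloxy)cyclopent-2-ene-1-carbaldehyde, via sodium nitronate 5 (not isolated)
Conditions: NaOMe, MeOH, 0 °C; then TiCl3 (aq), NH4OAc, pH 5–6, 0 °C → rt
Reagents that add atoms: water, O
Why: Reductive Nef reaction: trivalent titanium reduces the nitronate to the imine, which hydrolyses in the pH 5–6 buffer, a window that spares the silyl ether and leaves the α-stereocentre C5 and the β,γ-alkene of the aldehyde in place (6 is extracted and used at once).

Step 4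
Reactants: 7 1-(trimethylsilyl)propyne; 8 2,3-dibromopropene
Product: 10 (5-bromohex-5-en-1-yn-1-yl)trimethylsilane, via lithiated silylpropyne 9 (not isolated)
Conditions: n-BuLi, THF, −78 → −20 °C; then 8, −78 °C → rt
Reagents that add atoms: none
Why: SN2 alkylation of a silyl-capped propargyllithium at the allylic bromide (the silyl group directs reaction to the propargylic carbon, the vinylic bromide is inert).

Step 5
Reactants: 10 silylated bromoenyne
Product: 11 2-bromohex-1-en-5-yne
Conditions: K2CO3 (cat.), MeOH, rt
Reagents that add atoms: none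
Why: Carbonate-catalysed methanolysis of the alkynyl C–Si bond (protodesilylation), to which the bromoalkene is indifferent.

Step 6
Reactants: 11 2-bromohex-1-en-5-yne; 12 methyl chloroformate
Product: 14 methyl 6-bromohept-6-en-2-ynoate, via lithium acetylide 13 (not isolated)
Conditions: LiN(i-Pr)2, THF, −78 °C; then 12, −78 → 0 °C
Reagents that add atoms: none
Why: Amide-base deprotonation of the terminal alkyne, which avoids bromine–lithium exchange, followed by C-acylation of the acetylide with the chloroformate.

Step 7
Reactants: 14 bromoenynoate; 15 2-(iodomethyl)-4,4,5,5-tetramethyl-1,3,2-dioxaborolane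
Product: 17 methyl (Z)-6-bromo-2-[(4,4,5,5-tetramethyl-1,3,2-dioxaborolan-2-yl)methyl]hepta-2,6-dienoate, via α-alanyl acrylate 16 (not isolated)
Conditions: i-Bu2AlH, HMPA, THF, 0 °C; then 15, 0 °C → rt
Reagents that add atoms: none
Why: Syn-hydroalumination of the ynoate puts aluminium on the α-carbon and hydrogen on C7 cis to it, and alkylation with the iodomethylboronate (boronate complex, 1,2-shift) retains that geometry, so C8 ends cis to the ester and trans to CH2B; SN2′ borylation of the matching Morita–Baylis–Hillman acetate was not chosen because it favours the opposite alkene geometry, which leads to the cis lactone.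

Step 8
Reactants: 6 ring A aldehyde; 17 (Z)-allylboronate
Product: 19 (4S,5R)-4-(3-bromobut-3-en-1-yl)-5-[(1S,4R)-4-(tert-butyldimethylsilyloxy)cyclopent-2-en-1-yl]-3-methylideneoxolan-2-one, via homoallylic borate 18 (not isolated)
Conditions: Sc(OTf)3 (10 mol %), toluene, −20 °C → rt; then p-TsOH (5 mol %), rt
Reagents that add atoms: none
Why: Sc(OTf)3 binds a dioxaborolane oxygen and raises the Lewis acidity of boron, so the aldehyde oxygen of 6 coordinates to boron and C7 attacks C6 through a closed six-membered chair transition state with allylic transposition (C11=C13 is created and borate 18 results). The closest known reaction type is the Lewis-acid-accelerated addition of 2-alkoxycarbonyl allylboronates to aldehydes with in situ lactonisation to α-methylene-γ-butyrolactones. The only ring closed is the lactone, by 5-exo-trig acyl substitution of the C6 borate oxygen at ester carbon C12 with loss of the methoxyboronate, completed by a trace of p-TsOH. C7 is controlled by the alkene geometry: C8, trans to CH2B, sits pseudo-equatorial in the chair, which gives the 6,7-anti adduct and hence the trans lactone. C6 is controlled by C5 through a Felkin–Anh rotamer (C5–C1 sp2 bond anti to the forming bond, C4H2 next to the carbonyl oxygen, H5 towards the incoming C7), which reagents of this E-crotyl type accommodate without syn-pentane strain. Addition must outrun enolisation of the β,γ-unsaturated aldehyde, which the base-free medium, the catalysed low-temperature addition and the immediate use of 6 secure, while the vinylic bromide, silyl ether and ring A alkene are spectators.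

Step 9
Reactants: 19 trans α-methylene lactone
Product: 20 11βH-13-(dimethylamino) adduct of 19 ((3R,4S,5R)-lactone, CH2NMe2 trans to the C8 chain)
Conditions: Me2NH (2 M in THF), MeOH, 0 °C → rt
Reagents that add atoms: dimethylamine, CNC
Why: Reversible aza-Michael addition masks the exocyclic acrylate, the only competing acceptor for the later enolate and palladium chemistry; C11 settles with CH2N trans to the C7 chain and is erased in step 14.

Step 10
Reactants: 20 masked silyl ether
Product: 21 masked C3 allylic alcohol
Conditions: HF·pyridine, THF, 0 °C → rt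
Reagents that add atoms: none
Why: Fluoride-mediated desilylation in a mildly acidic medium, in which the protonated amine cannot leave by retro-Michael reaction.

Step 11
Reactants: 21 allylic alcohol
Product: 22 masked cyclopentenone (C3=O, C1=C2, 5αH)
Conditions: MnO2, CH2Cl2, rt
Reagents that add atoms: none
Why: Neutral heterogeneous allylic alcohol oxidation with MnO2, which leaves the tertiary amine, the bromoalkene and the γ-stereocentre C5 untouched.

Step 12
Reactants: 22 cyclopentenone; 23 dimethyl(methylidene)ammonium iodide (Eschenmoser's salt)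
Product: 25 4α-[(dimethylamino)methyl]cyclopentenone (C15 trans to C6 on ring A), via lithium dienolate 24 (not isolated)
Conditions: LiN(i-Pr)2, THF, −78 °C; then 23, −78 → −20 °C
Reagents that add atoms: none
Why: Kinetic α′-deprotonation at C4 (the only α-CH2 of the enone) and Mannich alkylation of the cross-conjugated enolate anti to the C5 side chain install C15 regiospecifically as a second masked methylene, whose C4 configuration is erased in step 14.

Step 13
Reactants: 25 bromoalkenyl enone
Product: 26 4α,11α-bis[(dimethylamino)methyl]-3-oxoguai-10(14)-en-12,6α-olide (1αH,5αH,6βH,7αH)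
Conditions: Pd(OAc)2 (10 mol %), PPh3 (25 mol %), HCO2Na, n-Bu4NCl, DMF, 70 °C
Reagents that add atoms: none
Why: Intramolecular reductive Heck reaction (7-exo-trig): oxidative addition at C10–Br and syn-carbopalladation of the enone at β-carbon C1 on the face that carries C6 leave palladium on C2 without a syn β-hydrogen, so formate-derived hydride releases the ketone and the tether sets H1 cis to H5.

Step 14
Reactants: 26 bis(amine)
Product: 28 dehydrozaluzanin C (3-oxoguaia-4(15),10(14),11(13)-trien-12,6α-olide), via bis(ammonium) diiodide 27 (not isolated)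
Conditions: MeI, MeOH, rt; then NaHCO3 (aq), CH2Cl2, rt
Reagents that add atoms: none
Why: Exhaustive methylation and double Hofmann-type E1cB elimination from the two β-ammonio carbonyl units unveil C4=C15 and C11=C13 at room temperature without touching C1, C5, C6 or C7.

Step 15
Reactants: 28 dehydrozaluzanin C (one part)
Product: 29 3-(tert-butyldimethylsilyloxy)guaia-2,4(15),10(14),11(13)-tetraen-12,6α-olide
Conditions: TBSOTf, Et3N, CH2Cl2, −78 → 0 °C
Reagents that add atoms: tert-butyldimethylsilyl trifluoromethanesulfonate, CC(C)(C)[Si](C)(C)OS(=O)(=O)C(F)(F)F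
Why: Soft enolisation to a silyl enol ether; C2 is the only enolisable position of the ketone, so a single dienol ether forms.

Step 16
Reactants: 29 silyl dienol ether; 28 dehydrozaluzanin C (dienophile, 2 equiv)
Product: 31 Diels–Alder adduct (bonds C2–C4′ and C14–C15′, C1=C10, 2αH, 5αH), via cross-conjugated dienone 30 (not isolated)
Conditions: Pd(OAc)2 (1.05 equiv), degassed MeCN, rt, Ar
Reagents that add atoms: none
Why: Saegusa–Ito dehydrogenation releases the s-cis-locked C2=C1–C10=C14 dienone at low stationary concentration, and the excess of 28 traps it in an intermolecular Diels–Alder reaction with "ortho" regiochemistry on the convex α face of C4′=C15′ (the face of H1′ and H5′) with C3′=O endo, which sets spiro centre C4′ while C2 is only transient.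

Step 17
Reactants: 31 Diels–Alder adduct
Product: 33 target CNP0221188.1, via 5α-H enone 32 (not isolated)
Conditions: DBU (0.2 equiv), degassed CH2Cl2, rt, Ar; chromatography, 32 resubmitted
Reagents that add atoms: none
Why: Base-mediated β,γ→α,β enone isomerisation: DBU removes the doubly activated C2–H, the dienolate is protonated at C10 on the α face turned away from folded ring B to give conjugated enone 32, and because C5–H is now the second γ-hydrogen of this enone it exchanges through the cross-conjugated dienolate (vinylogous epimerisation), the channel by which the 5,6-syn arrangement of 33 is reached, while oxygen is excluded to prevent autoxidation at C10.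

Compound list
1 | (1S,4R)-4-hydroxycyclopent-2-en-1-yl acetate (cis; carbinol carbon R) | CC(=O)O[C@@H]1C=C[C@H](O)C1 | starting material
2 | (1S,4R)-4-(tert-butyldimethylsilyloxy)cyclopent-2-en-1-yl acetate | CC(=O)O[C@@H]1C=C[C@H](O[Si](C)(C)C(C)(C)C)C1 | intermediate
3 | nitromethane | C[N+](=O)[O-] | starting material
4 | tert-butyl(dimethyl){[(1R,4S)-4-(nitromethyl)cyclopent-2-en-1-yl]oxy}silane | O=[N+]([O-])C[C@@H]1C=C[C@H](O[Si](C)(C)C(C)(C)C)C1 | intermediate
5 | sodium nitronate of 4 | [Na+].[O-][N+]([O-])=C[C@@H]1C=C[C@H](O[Si](C)(C)C(C)(C)C)C1 | intermediate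
6 | (1S,4R)-4-(tert-butyldimethylsilyloxy)cyclopent-2-ene-1-carbaldehyde (cis) | O=C[C@@H]1C=C[C@H](O[Si](C)(C)C(C)(C)C)C1 | intermediate
7 | 1-(trimethylsilyl)propyne | CC#C[Si](C)(C)C | starting material
8 | 2,3-dibromopropene | C=C(Br)CBr | starting material
9 | 3-lithio-1-(trimethylsilyl)propyne | [Li]CC#C[Si](C)(C)C | intermediate
10 | (5-bromohex-5-en-1-yn-1-yl)trimethylsilane | C=C(Br)CCC#C[Si](C)(C)C | intermediate
11 | 2-bromohex-1-en-5-yne | C=C(Br)CCC#C | intermediate
12 | methyl chloroformate | COC(=O)Cl | starting material
13 | lithium acetylide of 11 | [Li]C#CCCC(Br)=C | intermediate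
14 | methyl 6-bromohept-6-en-2-ynoate | COC(=O)C#CCCC(Br)=C | intermediate
15 | 2-(iodomethyl)-4,4,5,5-tetramethyl-1,3,2-dioxaborolane | ICB1OC(C)(C)C(C)(C)O1 | starting material
16 | methyl 6-bromo-2-(diisobutylalanyl)hepta-2,6-dienoate (chain cis to ester) | COC(=O)/C(=C\CCC(Br)=C)[Al](CC(C)C)CC(C)C | intermediate
17 | methyl (Z)-6-bromo-2-[(4,4,5,5-tetramethyl-1,3,2-dioxaborolan-2-yl)methyl]hepta-2,6-dienoate | COC(=O)/C(=C\CCC(Br)=C)CB1OC(C)(C)C(C)(C)O1 | intermediate
18 | C6-O-pinacolboryl homoallylic ester (6,7-anti, Felkin at C5/C6) | COC(=O)C(=C)[C@H](CCC(Br)=C)[C@H](OB1OC(C)(C)C(C)(C)O1)[C@@H]1C=C[C@H](O[Si](C)(C)C(C)(C)C)C1 | intermediate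
19 | (4S,5R)-4-(3-bromobut-3-en-1-yl)-5-[(1S,4R)-4-(tert-butyldimethylsilyloxy)cyclopent-2-en-1-yl]-3-methylideneoxolan-2-one (5αH,6βH,7αH) | C=C(Br)CC[C@H]1C(=C)C(=O)O[C@@H]1[C@@H]1C=C[C@H](O[Si](C)(C)C(C)(C)C)C1 | intermediate
20 | 11βH-13-(dimethylamino) adduct of 19 | C=C(Br)CC[C@H]1[C@H](CN(C)C)C(=O)O[C@@H]1[C@@H]1C=C[C@H](O[Si](C)(C)C(C)(C)C)C1 | intermediate
21 | C3 allylic alcohol from 20 | C=C(Br)CC[C@H]1[C@H](CN(C)C)C(=O)O[C@@H]1[C@@H]1C=C[C@H](O)C1 | intermediate
22 | masked cyclopentenone (C3=O, C1=C2, 5αH) | C=C(Br)CC[C@H]1[C@H](CN(C)C)C(=O)O[C@@H]1[C@@H]1C=CC(=O)C1 | intermediate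
23 | dimethyl(methylidene)ammonium iodide | C=[N+](C)C.[I-] | starting material
24 | lithium cross-conjugated dienolate of 22 (C3–OLi, C3=C4) | C=C(Br)CC[C@H]1[C@H](CN(C)C)C(=O)O[C@@H]1[C@@H]1C=CC(O[Li])=C1 | intermediate
25 | 4α-[(dimethylamino)methyl] derivative of 22 (4βH, 5αH) | C=C(Br)CC[C@H]1[C@H](CN(C)C)C(=O)O[C@@H]1[C@@H]1C=CC(=O)[C@H]1CN(C)C | intermediate
26 | 4α,11α-bis[(dimethylamino)methyl]-3-oxoguai-10(14)-en-12,6α-olide (1αH,5αH,6βH,7αH) | CN(C)C[C@@H]1C(=O)C[C@H]2C(=C)CC[C@H]3[C@H](CN(C)C)C(=O)O[C@@H]3[C@@H]12 | intermediate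
27 | bis(trimethylammonium) diiodide of 26 | [I-].[I-].C[N+](C)(C)C[C@@H]1C(=O)C[C@H]2C(=C)CC[C@H]3[C@H](C[N+](C)(C)C)C(=O)O[C@@H]3[C@@H]12 | intermediate
28 | dehydrozaluzanin C (1αH,5αH,6βH,7αH) | C=C1C(=O)C[C@H]2C(=C)CC[C@H]3C(=C)C(=O)O[C@@H]3[C@@H]12 | intermediate
29 | 3-(tert-butyldimethylsilyloxy)guaia-2,4(15),10(14),11(13)-tetraen-12,6α-olide | C=C1C(O[Si](C)(C)C(C)(C)C)=C[C@H]2C(=C)CC[C@H]3C(=C)C(=O)O[C@@H]3[C@@H]12 | intermediate
30 | 3-oxoguaia-1,4(15),10(14),11(13)-tetraen-12,6α-olide (5αH) | C=C1C(=O)C=C2C(=C)CC[C@H]3C(=C)C(=O)O[C@@H]3[C@@H]12 | intermediate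
31 | Diels–Alder adduct (C1=C10, 2αH, 5αH; C2 on the α face of C4′) | C=C1C(=O)[C@@H]2C3=C(CC[C@H]4C(=C)C(=O)O[C@@H]4[C@@H]13)CC[C@]21C(=O)C[C@H]2C(=C)CC[C@H]3C(=C)C(=O)O[C@@H]3[C@H]21 | intermediate
32 | conjugated enone, 5αH,10αH isomer | C=C1C(=O)C2=C3[C@H](CC[C@H]4C(=C)C(=O)O[C@@H]4[C@@H]13)CC[C@]21C(=O)C[C@H]2C(=C)CC[C@H]3C(=C)C(=O)O[C@@H]3[C@H]21 | intermediate
33 | CNP0221188.1 (C1=C2 enone; 5βH,6βH,7αH,10αH; 1′αH,5′αH,6′βH,7′αH; C2 on the α face of C4′) | C=C1C(=O)C2=C3[C@H](CC[C@H]4C(=C)C(=O)O[C@@H]4[C@H]13)CC[C@]21C(=O)C[C@H]2C(=C)CC[C@H]3C(=C)C(=O)O[C@@H]3[C@H]21 | target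

Total step count: 17. Longest linear sequence: 14 steps (7 → 33, steps 4–17).

Steps most likely to fail

In step 8 the ester-deactivated boronate may add so slowly that the aldehyde enolises first. That would cost the C5 configuration or move the alkene into conjugation. The Felkin bias of the flat cyclopentenyl group may also be modest.
- The fallback sets out from 17 (with 6). KHF2 in aqueous MeOH converts the pinacol boronate into the potassium allyltrifluoroborate F1.
- With BF3·OEt2 in CH2Cl2 at −78 °C, F1 releases the much more electrophilic allyldifluoroborane. It should add to 6 within minutes through the same chair, before enolisation can compete.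
- Aqueous work-up gives the open-chain anti hydroxy ester F2, a stage at which a C6 epimer can be removed by chromatography.
- PPTS in warm toluene lactonises F2 and the route is rejoined at 19.

In step 13 the 7-exo insertion may be slower than hydride transfer to the alkenylpalladium bromide, so that the C10–Br bond is merely reduced. Palladium hydride may also move the C10=C14 alkene into the ring.
- The fallback sets out from 25. Miyaura borylation (PdCl2(dppf), B2pin2, KOAc, dioxane, 80 °C) gives the alkenylboronate F3.
- An intramolecular Hayashi–Miyaura 1,4-addition ([Rh(cod)OH]2, dioxane–H2O, 40 °C) then closes C1–C10 through an alkenylrhodium species that has no hydride partner.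
- Protonation of the rhodium enolate comes back to the route at 26.

In step 17 the inversion at C5 rests on an equilibrium that no element of the substrate enforces. A torsional analysis of ring B suggests it prefers H5 anti to H6, so 33 may be only a minor component. Long contact with base also invites vinylogous β-elimination of the C6 lactone oxygen or autoxidation at C10.
- The fallback stops the DBU treatment as soon as conjugation is complete and isolates 32.
- From 32, TBSOTf/Et3N (CH2Cl2, −78 °C) traps the C5 dienolate as the 3-silyloxyfulvene F4, in which C5 is planar.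
- C5 is then protonated at −78 °C under reagent control with a BINOL·SnCl4 Lewis-acid-assisted Brønsted acid, the BINOL antipode being chosen for delivery to the β face.
- This replaces a thermodynamic problem by a kinetic protonation of a silyl enol ether and comes back at 33.

Further compounds
F1 | step 8 | potassium (Z)-[6-bromo-2-(methoxycarbonyl)hepta-2,6-dien-1-yl]trifluoroborate | [K+].COC(=O)/C(=C\CCC(Br)=C)C[B-](F)(F)F
F2 | step 8 | open-chain anti hydroxy ester (free C6–OH form of 18) | COC(=O)C(=C)[C@H](CCC(Br)=C)[C@H](O)[C@@H]1C=C[C@H](O[Si](C)(C)C(C)(C)C)C1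
F3 | step 13 | C10 pinacol alkenylboronate corresponding to 25 | C=C(B1OC(C)(C)C(C)(C)O1)CC[C@H]1[C@H](CN(C)C)C(=O)O[C@@H]1[C@@H]1C=CC(=O)[C@H]1CN(C)C
F4 | step 17 | 3-(tert-butyldimethylsilyloxy)fulvene from 32 (C2=C3, C1=C5, C4=C15; 10αH) | C=C1C(O[Si](C)(C)C(C)(C)C)=C2C=3[C@H](CC[C@H]4C(=C)C(=O)O[C@@H]4C13)CC[C@]21C(=O)C[C@H]2C(=C)CC[C@H]3C(=C)C(=O)O[C@@H]3[C@H]21
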